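**Retrosynthetic overview**

1. Rings A, B and C and every C–C bond come intact from luteolin 1; no ring is formed in the route.
2. O–S disconnection at O7, O3' and O4' first: 1 is sulfated to the tris-sulfate salt 2, whose sulfate groups are both target substituents and oxidation-proof masks for the phenols.
3. Key disconnection, C3–O: oxygen is transferred to C2=C3 of 2 (epoxide 3, not isolated) and an SO3 donor opens the epoxide with loss of H3, giving the tetrasulfate salt 4 in one flask.
4. Salt 4 gives the free tetrakis(hydrogen sulfate) 5 (target) by cation exchange.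

Assumption: the target is achiral (no stereocentre, no stereogenic axis), so there is no enantiomer to control; the SMILES is read as the free tetrakis(hydrogen sulfate), which is released from its salt in the last step and kept cold and dry.

Reagent notes: Bu3N·SO3 (tributylsulfoammonium betaine) is a bench-stable SO3 donor, assumed to be bought. DMDO is used as a stock solution in acetone.

**Route**

Step 1
Reactants: 1 luteolin
Product: 2 tris(tributylammonium) luteolin 7,3',4'-tris-O-sulfate
Conditions: Bu3N·SO3 (3.6 equiv), MeCN–DMF (4:1), 60 °C, 6 h; SiO2 (CH2Cl2/MeOH)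
Reagents that add atoms: tributylsulfoammonium betaine (Bu3N·SO3), CCCC[N+](CCCC)(CCCC)S(=O)(=O)[O-]
Why: O-sulfation of phenols by sulfur trioxide transfer from an SO3–amine complex, in which the three free phenols attack sulfur and the phenolic proton ends on Bu3N, so the reagent is incorporated whole without a by-product and gives a lipophilic, chromatographable salt, while the 5-OH, locked in its hydrogen bond to the C4 carbonyl, is the least nucleophilic hydroxyl of a flavone and stays free; no stereocentre is formed.

Step 2
Reactants: 2 tris(tributylammonium) luteolin 7,3',4'-tris-O-sulfate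
Product: 4 tetrakis(tributylammonium) quercetin 3,7,3',4'-tetra-O-sulfate, via luteolin 2,3-epoxide tris-O-sulfate salt 3 (not isolated)
Conditions: DMDO (3 equiv, 0.07 M in acetone), CH2Cl2, 0 °C to rt, dark; evaporate; then Bu3N·SO3 (1.5 equiv), MeCN, 40 °C
Reagents that add atoms: dimethyldioxirane (DMDO), CC1(C)OO1; tributylsulfoammonium betaine (Bu3N·SO3), CCCC[N+](CCCC)(CCCC)S(=O)(=O)[O-]
Why: Proposed new method: one-flask C3–H sulfoxylation of a flavone, in which the sulfate monoesters already in place leave no oxidisable phenol (the catechol and 7-OH are masked as electron-poor, O–H-free aryl sulfates, the 5-OH is tied up in its hydrogen bond to C4=O, and the Bu3NH+ ions are protonated and inert), so the electrophilic dioxirane transfers oxygen only to the enol-ether-like C2=C3 bond through the usual concerted spiro transition state, which forms the C3–O bond (the two new stereocentres are racemic and are erased again); the 2,3-epoxide is the epoxide of an enol ether, so O-sulfonation by the SO3 donor opens it at C2 to an oxocarbenium ion stabilised by O1 and the aryl ring, and Bu3N removes the now doubly activated H3 to restore the aromatic pyranone as its 3-O-sulfate (if the epoxide first isomerises to the 3-hydroxyflavone, plain O-sulfation leads to the same product); closest known reaction types are dioxirane epoxidation of O-alkylated flavones with acid isomerisation to flavonols and O-sulfation of flavonols with SO3–amine complexes, neither shown on a polysulfated 5-hydroxyflavone, and an SO3-triggered eliminative epoxide opening to an enol sulfate is not known.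

Step 3
Reactants: 4 tetrakis(tributylammonium) quercetin 3,7,3',4'-tetra-O-sulfate
Product: 5 quercetin 3,7,3',4'-tetra-O-sulfate (free tetrakis(hydrogen sulfate))
Conditions: sulfonic acid cation-exchange resin (H+ form), H2O–MeOH (9:1), 0–5 °C; freeze-dry at once
Reagents that add atoms: none
Why: Cation exchange on a strongly acidic resin, which binds Bu3NH+ and releases H+ to the fully ionised aryl sulfates, while cold, dilute handling and immediate freeze-drying outrun the acid-catalysed hydrolysis of the sulfate esters; the product is achiral, so no stereocentre is at stake.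

**Compound list**

1 | luteolin (5,7,3',4'-tetrahydroxyflavone) | O=c1cc(-c2ccc(O)c(O)c2)oc2cc(O)cc(O)c12 | starting material
2 | tris(tributylammonium) luteolin 7,3',4'-tris-O-sulfate (5-OH free) | O=c1cc(-c2ccc(OS(=O)(=O)[O-])c(OS(=O)(=O)[O-])c2)oc2cc(OS(=O)(=O)[O-])cc(O)c12.CCCC[NH+](CCCC)CCCC.CCCC[NH+](CCCC)CCCC.CCCC[NH+](CCCC)CCCC | intermediate
3 | tris(tributylammonium) salt of the racemic 2,3-epoxide of 2 (2,3-epoxyflavanone; oxirane cis-fused to ring C, H3 and the aryl group on the face opposite to the oxirane oxygen; one enantiomer drawn) | O=C1[C@@H]2O[C@]2(c2ccc(OS(=O)(=O)[O-])c(OS(=O)(=O)[O-])c2)Oc2cc(OS(=O)(=O)[O-])cc(O)c21.CCCC[NH+](CCCC)CCCC.CCCC[NH+](CCCC)CCCC.CCCC[NH+](CCCC)CCCC | intermediate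
4 | tetrakis(tributylammonium) quercetin 3,7,3',4'-tetra-O-sulfate (5-OH free) | O=c1c(OS(=O)(=O)[O-])c(-c2ccc(OS(=O)(=O)[O-])c(OS(=O)(=O)[O-])c2)oc2cc(OS(=O)(=O)[O-])cc(O)c12.CCCC[NH+](CCCC)CCCC.CCCC[NH+](CCCC)CCCC.CCCC[NH+](CCCC)CCCC.CCCC[NH+](CCCC)CCCC | intermediate
5 | quercetin 3,7,3',4'-tetra-O-sulfate, free tetrakis(hydrogen sulfate), achiral | O=c1c(OS(=O)(=O)O)c(-c2ccc(OS(=O)(=O)O)c(OS(=O)(=O)O)c2)oc2cc(OS(=O)(=O)O)cc(O)c12 | target

**Totals**

Total step count: 3. Longest linear sequence: 3 (1 → 2 → 4 → 5).

**Steps most likely to fail** (the route has three steps, so all three are ranked)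

Step 2 (the proposed new step). Risks: slow epoxidation of a C2=C3 bond that carries an electron-poor aryl group; dioxirane attack on ring A ortho or para to the 5-OH; early isomerisation of 3 to the flavonol and its over-oxidation. The fallback uses known chemistry, sets out from 1 and comes back to the route at 4. Luteolin 1 is fully benzylated (BnBr, K2CO3, DMF, 80 °C; NaH for the chelated 5-OH if it lags) to 5,7,3',4'-tetra-O-benzylluteolin F1. DMDO in acetone/CH2Cl2 gives the isolable racemic 5,7,3',4'-tetra-O-benzylluteolin 2,3-epoxide F2, and catalytic p-TsOH in CH2Cl2 isomerises it to 5,7,3',4'-tetra-O-benzylquercetin F3. This epoxidation and isomerisation is the established conversion of an O-alkylated flavone into a flavonol. Hydrogenolysis (H2, Pd/C, zerovalent palladium on carbon, THF–MeOH) gives quercetin F4. Exhaustive sulfation of F4 with Bu3N·SO3 (4.5 equiv, MeCN–DMF, 60 °C) leaves the chelated 5-OH free and gives 4.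

Step 1. Risks: mixtures of di- and tris-sulfates, some 5-O-sulfation with excess reagent, and salts that are hard to separate. The fallback changes to a protected-sulfate approach, sets out from 1 and comes back at 2. Luteolin 1 reacts with 2,2,2-trichloroethyl chlorosulfate (3.3 equiv, Et3N, DMAP, THF, 0 °C) to give luteolin 7,3',4'-tris(2,2,2-trichloroethyl sulfate) F5, a neutral sulfate diester that is purified on silica like any ordinary organic compound. Reductive removal of the trichloroethyl groups (Zn dust, HCO2NH4, MeOH, rt) gives tris(ammonium) luteolin 7,3',4'-tris-O-sulfate F6. Repeated evaporation from MeOH with excess Bu3N drives off NH3 and gives 2.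

Step 3. Risk: the free aryl hydrogen sulfates hydrolyse autocatalytically during long contact with the acidic resin or on concentration. The fallback replaces ion exchange by precipitation metathesis, sets out from 4 and comes back at 5. Salt 4 is treated with Ba(OH)2 (2.0 equiv, H2O, 0 °C) and the liberated Bu3N is extracted into Et2O, leaving dibarium quercetin 3,7,3',4'-tetra-O-sulfate F7 in the water layer. Exactly 2.0 equiv of cold dilute H2SO4 precipitates BaSO4, which is centrifuged off, and the filtrate is freeze-dried to 5.

**Further compounds**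

F1 | step 2 | 5,7,3',4'-tetra-O-benzylluteolin | O=c1cc(-c2ccc(OCc3ccccc3)c(OCc3ccccc3)c2)oc2cc(OCc3ccccc3)cc(OCc3ccccc3)c12
F2 | step 2 | racemic 5,7,3',4'-tetra-O-benzylluteolin 2,3-epoxide (oxirane cis-fused to ring C; one enantiomer drawn) | O=C1[C@@H]2O[C@]2(c2ccc(OCc3ccccc3)c(OCc3ccccc3)c2)Oc2cc(OCc3ccccc3)cc(OCc3ccccc3)c21
F3 | step 2 | 5,7,3',4'-tetra-O-benzylquercetin | O=c1c(O)c(-c2ccc(OCc3ccccc3)c(OCc3ccccc3)c2)oc2cc(OCc3ccccc3)cc(OCc3ccccc3)c12
F4 | step 2 | quercetin | O=c1c(O)c(-c2ccc(O)c(O)c2)oc2cc(O)cc(O)c12
F5 | step 1 | luteolin 7,3',4'-tris(2,2,2-trichloroethyl sulfate) | O=c1cc(-c2ccc(OS(=O)(=O)OCC(Cl)(Cl)Cl)c(OS(=O)(=O)OCC(Cl)(Cl)Cl)c2)oc2cc(OS(=O)(=O)OCC(Cl)(Cl)Cl)cc(O)c12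
F6 | step 1 | tris(ammonium) luteolin 7,3',4'-tris-O-sulfate | O=c1cc(-c2ccc(OS(=O)(=O)[O-])c(OS(=O)(=O)[O-])c2)oc2cc(OS(=O)(=O)[O-])cc(O)c12.[NH4+].[NH4+].[NH4+]
F7 | step 3 | dibarium quercetin 3,7,3',4'-tetra-O-sulfate | O=c1c(OS(=O)(=O)[O-])c(-c2ccc(OS(=O)(=O)[O-])c(OS(=O)(=O)[O-])c2)oc2cc(OS(=O)(=O)[O-])cc(O)c12.[Ba+2].[Ba+2]
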